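**Retrosynthetic overview**
1. The (E)-styryl C(sp2)–aryl bond is cut first (Heck): an 8-iodo-7-methoxycoumarin plus a cyclohexene carrying a vinyl group on its quaternary carbon; the vinyl goes back to an aldehyde and that to a ring ester.
2. The quaternary methyl is cut next: enolate methylation of the ring ester, anti to the neighbouring aryl group, sets the second stereocentre.
3. The cyclohexene C=C is cut by ring-closing metathesis to an acyclic propenyl/isopropenyl diene acid.
4. The bond from the aryl-bearing carbon to the α-carbon of that acid is an Ireland–Claisen bond. It leads back to an (R)-allylic ester whose carbinol centre, the first stereocentre, comes from ketoreductase reduction of an aryl enone (Heck product of a 6-bromo-7-methoxycoumarin).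
5. Ring order: pyranone ring of the 6-bromocoumarin first (Wittig–lactonisation of a salicylaldehyde), cyclohexene ring second (metathesis); the other coumarin ring is bought preformed and only iodinated and O-methylated.

Assumption: a commercial enzyme panel contains an (R)-selective ketoreductase that accepts the aryl enone of step 3; the aryl-bearing ring CH is called the benzylic centre throughout.

**Step 1**
Reactants: 1 5-bromo-2-hydroxy-4-methoxybenzaldehyde
Product: 3 6-bromo-7-methoxy-2H-chromen-2-one, via hydroxycinnamate ester 2 (not isolated)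
Conditions: Ph3P=CHCO2Et (1.2 equiv), PhNEt2, reflux (215 °C), 3 h
Reagents that add atoms: ethyl (triphenylphosphoranylidene)acetate, CCOC(=O)C=P(c1ccccc1)(c1ccccc1)c1ccccc1
Why: Wittig olefination of the salicylaldehyde gives the 2-hydroxycinnamate, which isomerises to the Z form at this temperature and lactonises with loss of ethanol (Wittig–lactonisation coumarin synthesis); no stereocentre is formed.

**Step 2**
Reactants: 3 6-bromo-7-methoxy-2H-chromen-2-one; 4 but-3-en-2-one
Product: 5 7-methoxy-6-[(1E)-3-oxobut-1-en-1-yl]-2H-chromen-2-one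
Conditions: Pd(OAc)2 (3 mol%), P(o-tol)3 (6 mol%), NaOAc, DMF, 110 °C, sealed tube
Reagents that add atoms: none
Why: Mizoroki–Heck reaction in which oxidative addition of the aryl bromide, insertion of the enone at its terminal carbon and syn-β-hydride elimination give the E-enone; no stereocentre is formed.

**Step 3**
Reactants: 5 7-methoxy-6-[(1E)-3-oxobut-1-en-1-yl]-2H-chromen-2-one
Product: 6 6-[(1E,3R)-3-hydroxybut-1-en-1-yl]-7-methoxy-2H-chromen-2-one
Conditions: (R)-selective ketoreductase (NADPH-dependent alcohol dehydrogenase), NADP+ (cat.), iPrOH (10 equiv), phosphate buffer pH 7.0/DMSO 9:1, 30 °C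
Reagents that add atoms: none
Why: Enzymatic asymmetric ketone reduction in which the ketoreductase transfers hydride from NADPH to one enantiotopic face of the methyl ketone (anti-Prelog delivery), setting the first stereocentre as (R) in high ee while the alkene and lactone are untouched and propan-2-ol regenerates the cofactor.

**Step 4**
Reactants: 7 5-oxohexanoic acid
Product: 8 5-methylhex-5-enoic acid
Conditions: MePPh3Br (1.3 equiv), KOtBu (2.4 equiv), THF, 0 °C → rt; then 1 M HCl
Reagents that add atoms: methyltriphenylphosphonium bromide, C[P+](c1ccccc1)(c1ccccc1)c1ccccc1.[Br-]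
Why: Wittig methylenation of the ketone (the acid is carried as its potassium carboxylate) installs the isopropenyl end needed for the later ring closure; no stereocentre is formed.

**Step 5**
Reactants: 6 6-[(1E,3R)-3-hydroxybut-1-en-1-yl]-7-methoxy-2H-chromen-2-one; 8 5-methylhex-5-enoic acid
Product: 9 (2R,3E)-4-(7-methoxy-2-oxo-2H-chromen-6-yl)but-3-en-2-yl 5-methylhex-5-enoate
Conditions: DCC (1.1 equiv), DMAP (10 mol%), CH2Cl2, 0 °C → rt
Reagents that add atoms: none
Why: Steglich esterification acylates the oxygen only, so the carbinol C–O bond and its (R) configuration are untouched.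

**Step 6**
Reactants: 9 (2R,3E)-4-(7-methoxy-2-oxo-2H-chromen-6-yl)but-3-en-2-yl 5-methylhex-5-enoate
Product: 12 (3S,4E)-3-(7-methoxy-2-oxo-2H-chromen-6-yl)-2-(3-methylbut-3-en-1-yl)hex-4-enoic acid (C2 epimers), via silyl ketene acetal 10 (not isolated), via trimethylsilyl ester 11 (not isolated)
Conditions: LiN(SiMe3)2 (1.3 equiv), Me3SiCl (2 equiv), THF, −78 °C → 40 °C; then 1 M HCl
Reagents that add atoms: none
Why: Ireland–Claisen rearrangement in which the silyl ketene acetal undergoes a suprafacial [3,3]-sigmatropic shift through a chair transition state with the carbinol methyl equatorial, so the (R) C–O centre is traded for the new benzylic C–C stereocentre (3S) and an E-propenyl group, while the α-centre forms as an epimer mixture that is planarised again in step 9.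

**Step 7**
Reactants: 12 (3S,4E)-3-(7-methoxy-2-oxo-2H-chromen-6-yl)-2-(3-methylbut-3-en-1-yl)hex-4-enoic acid
Product: 13 2-(trimethylsilyl)ethyl (3S,4E)-3-(7-methoxy-2-oxo-2H-chromen-6-yl)-2-(3-methylbut-3-en-1-yl)hex-4-enoate (C2 epimers)
Conditions: Me3SiCH2CH2OH (1.5 equiv), DCC, DMAP (10 mol%), CH2Cl2, rt
Reagents that add atoms: 2-(trimethylsilyl)ethanol, C[Si](C)(C)CCO
Why: Steglich esterification installs a fluoride-cleavable ester, so the hindered carboxyl group can later be freed without hydroxide or hydride that would attack the coumarin lactone.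

**Step 8**
Reactants: 13 2-(trimethylsilyl)ethyl (3S,4E)-3-(7-methoxy-2-oxo-2H-chromen-6-yl)-2-(3-methylbut-3-en-1-yl)hex-4-enoate
Product: 14 2-(trimethylsilyl)ethyl (2S)-2-(7-methoxy-2-oxo-2H-chromen-6-yl)-4-methylcyclohex-3-ene-1-carboxylate (C1 epimers)
Conditions: second-generation Grubbs catalyst RuCl2(=CHPh)(H2IMes)(PCy3) (5 mol%), CH2Cl2, 40 °C
Reagents that add atoms: none
Why: Ring-closing metathesis between the propenyl and isopropenyl groups closes the cyclohexene with its trisubstituted C=C fixed next to the benzylic carbon and expels propene; the benzylic stereocentre is a spectator.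

**Step 9**
Reactants: 14 2-(trimethylsilyl)ethyl (2S)-2-(7-methoxy-2-oxo-2H-chromen-6-yl)-4-methylcyclohex-3-ene-1-carboxylate
Product: 16 2-(trimethylsilyl)ethyl (1R,2R)-2-(7-methoxy-2-oxo-2H-chromen-6-yl)-1,4-dimethylcyclohex-3-ene-1-carboxylate (aryl cis to ester), via lithium ester enolate 15 (not isolated)
Conditions: LiN(iPr)2 (1.15 equiv), THF, −78 °C, 45 min; MeI (3 equiv), DMPU, −78 → −40 °C
Reagents that add atoms: iodomethane, CI
Why: Ester enolate alkylation in which enolisation makes the α-carbon planar (converging both epimers) and iodomethane attacks the face anti to the neighbouring aryl group, which sits pseudoaxial to avoid A(1,3) strain, so the quaternary stereocentre forms with methyl trans and ester cis to the aryl group (1,2-induction).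

**Step 10**
Reactants: 16 2-(trimethylsilyl)ethyl (1R,2R)-2-(7-methoxy-2-oxo-2H-chromen-6-yl)-1,4-dimethylcyclohex-3-ene-1-carboxylate
Product: 17 (1R,2R)-2-(7-methoxy-2-oxo-2H-chromen-6-yl)-1,4-dimethylcyclohex-3-ene-1-carboxylic acid
Conditions: Bu4NF (2 equiv), THF, rt; then 1 M HCl (work-up)
Reagents that add atoms: none
Why: Fluoride attack at silicon triggers β-elimination of the 2-(trimethylsilyl)ethyl ester to carboxylate, ethene and Me3SiF, a deprotection that does not depend on access to the hindered acyl carbon and spares the lactone and both stereocentres.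

**Step 11**
Reactants: 17 (1R,2R)-2-(7-methoxy-2-oxo-2H-chromen-6-yl)-1,4-dimethylcyclohex-3-ene-1-carboxylic acid
Product: 19 (1R,2R)-2-(7-methoxy-2-oxo-2H-chromen-6-yl)-1,4-dimethylcyclohex-3-ene-1-carbaldehyde, via acid chloride 18 (not isolated)
Conditions: Me2C=C(Cl)NMe2 (1.2 equiv), CH2Cl2, 0 °C → rt; then LiAlH(OtBu)3 (1.1 equiv), THF, −78 °C
Reagents that add atoms: none
Why: Neutral acid chloride formation with the Ghosez reagent followed by partial reduction with the bulky hydride LiAlH(OtBu)3 stops at the aldehyde and leaves lactone and alkenes alone at −78 °C; the quaternary centre has no α-hydrogen and cannot epimerise.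

**Step 12**
Reactants: 19 (1R,2R)-2-(7-methoxy-2-oxo-2H-chromen-6-yl)-1,4-dimethylcyclohex-3-ene-1-carbaldehyde
Product: 20 6-[(1S,6S)-6-ethenyl-3,6-dimethylcyclohex-2-en-1-yl]-7-methoxy-2H-chromen-2-one
Conditions: MePPh3Br (1.5 equiv), KOtBu (1.4 equiv), THF, 0 °C; add 19, 0 °C → rt
Reagents that add atoms: methyltriphenylphosphonium bromide, C[P+](c1ccccc1)(c1ccccc1)c1ccccc1.[Br-]
Why: Wittig methylenation of the non-enolisable aldehyde, which is far more electrophilic toward the ylide than the lactone at 0 °C, gives the vinyl group without touching either stereocentre (the descriptors change only through CIP priorities).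

**Step 13**
Reactants: 21 7-hydroxy-2H-chromen-2-one
Product: 22 7-hydroxy-8-iodo-2H-chromen-2-one
Conditions: I2 (1.05 equiv), KI, 25% aq. NH3, rt; then 2 M HCl to pH 3
Reagents that add atoms: iodine, [I][I]
Why: Electrophilic aromatic iodination of the phenoxide takes place at C8, the position ortho to the phenoxide oxygen and next to the ring oxygen that is the usual site of electrophilic attack in 7-hydroxycoumarins; no stereocentre is formed.

**Step 14**
Reactants: 22 7-hydroxy-8-iodo-2H-chromen-2-one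
Product: 23 8-iodo-7-methoxy-2H-chromen-2-one
Conditions: MeI (1.5 equiv), K2CO3 (1.5 equiv), acetone, reflux
Reagents that add atoms: iodomethane, CI
Why: Williamson ether synthesis in which the phenoxide is O-methylated by SN2 attack on iodomethane; no stereocentre is formed.

**Step 15**
Reactants: 20 6-[(1S,6S)-6-ethenyl-3,6-dimethylcyclohex-2-en-1-yl]-7-methoxy-2H-chromen-2-one; 23 8-iodo-7-methoxy-2H-chromen-2-one
Product: 24 7-methoxy-6-[(1S,6S)-6-[(E)-2-(7-methoxy-2-oxo-2H-chromen-8-yl)ethenyl]-3,6-dimethylcyclohex-2-en-1-yl]-2H-chromen-2-one (target)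
Conditions: Pd(OAc)2 (10 mol%), Bu4NCl (1 equiv), NaHCO3 (2.5 equiv), DMF, 90 °C
Reagents that add atoms: none
Why: Mizoroki–Heck reaction under ligand-free conditions in which the arylpalladium adds to the unhindered terminal carbon of the vinyl group and syn-β-hydride elimination, possible only toward the new aryl-bearing carbon because the other neighbour is quaternary, gives the E-alkene with both stereocentres as spectators.

**Compound list**
1 | 5-bromo-2-hydroxy-4-methoxybenzaldehyde | O=Cc1cc(Br)c(OC)cc1O | starting material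
2 | ethyl 3-(5-bromo-2-hydroxy-4-methoxyphenyl)prop-2-enoate (E/Z mixture, not isolated) | CCOC(=O)C=Cc1cc(Br)c(OC)cc1O | intermediate
3 | 6-bromo-7-methoxy-2H-chromen-2-one | COc1cc2oc(=O)ccc2cc1Br | intermediate
4 | but-3-en-2-one | CC(=O)C=C | starting material
5 | 7-methoxy-6-[(1E)-3-oxobut-1-en-1-yl]-2H-chromen-2-one | CC(=O)/C=C/c1cc2ccc(=O)oc2cc1OC | intermediate
6 | 6-[(1E,3R)-3-hydroxybut-1-en-1-yl]-7-methoxy-2H-chromen-2-one | C[C@@H](O)/C=C/c1cc2ccc(=O)oc2cc1OC | intermediate
7 | 5-oxohexanoic acid | CC(=O)CCCC(=O)O | starting material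
8 | 5-methylhex-5-enoic acid | C=C(C)CCCC(=O)O | intermediate
9 | (2R,3E)-4-(7-methoxy-2-oxo-2H-chromen-6-yl)but-3-en-2-yl 5-methylhex-5-enoate | C[C@@H](OC(=O)CCCC(C)=C)/C=C/c1cc2ccc(=O)oc2cc1OC | intermediate
10 | 7-methoxy-6-[(1E,3R)-3-({5-methyl-1-[(trimethylsilyl)oxy]hexa-1,5-dien-1-yl}oxy)but-1-en-1-yl]-2H-chromen-2-one (silyl ketene acetal of 9, ketene acetal geometry undefined, not isolated) | C[C@@H](OC(O[Si](C)(C)C)=CCCC(C)=C)/C=C/c1cc2ccc(=O)oc2cc1OC | intermediate
11 | trimethylsilyl (3S,4E)-3-(7-methoxy-2-oxo-2H-chromen-6-yl)-2-(3-methylbut-3-en-1-yl)hex-4-enoate (C2 epimers, not isolated) | C/C=C/[C@H](c1cc2ccc(=O)oc2cc1OC)C(CCC(C)=C)C(=O)O[Si](C)(C)C | intermediate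
12 | (3S,4E)-3-(7-methoxy-2-oxo-2H-chromen-6-yl)-2-(3-methylbut-3-en-1-yl)hex-4-enoic acid (C2 epimers) | C/C=C/[C@H](c1cc2ccc(=O)oc2cc1OC)C(CCC(C)=C)C(=O)O | intermediate
13 | 2-(trimethylsilyl)ethyl (3S,4E)-3-(7-methoxy-2-oxo-2H-chromen-6-yl)-2-(3-methylbut-3-en-1-yl)hex-4-enoate (C2 epimers) | C/C=C/[C@H](c1cc2ccc(=O)oc2cc1OC)C(CCC(C)=C)C(=O)OCC[Si](C)(C)C | intermediate
14 | 2-(trimethylsilyl)ethyl (2S)-2-(7-methoxy-2-oxo-2H-chromen-6-yl)-4-methylcyclohex-3-ene-1-carboxylate (C1 epimers) | COc1cc2oc(=O)ccc2cc1[C@H]1C=C(C)CCC1C(=O)OCC[Si](C)(C)C | intermediate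
15 | lithium enolate of 14 (exocyclic ester enolate at ring C1, benzylic centre unchanged, not isolated) | COc1cc2oc(=O)ccc2cc1[C@H]1C=C(C)CCC1=C(O[Li])OCC[Si](C)(C)C | intermediate
16 | 2-(trimethylsilyl)ethyl (1R,2R)-2-(7-methoxy-2-oxo-2H-chromen-6-yl)-1,4-dimethylcyclohex-3-ene-1-carboxylate (aryl cis to ester, trans to the 1-methyl) | COc1cc2oc(=O)ccc2cc1[C@H]1C=C(C)CC[C@@]1(C)C(=O)OCC[Si](C)(C)C | intermediate
17 | (1R,2R)-2-(7-methoxy-2-oxo-2H-chromen-6-yl)-1,4-dimethylcyclohex-3-ene-1-carboxylic acid | COc1cc2oc(=O)ccc2cc1[C@H]1C=C(C)CC[C@@]1(C)C(=O)O | intermediate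
18 | (1R,2R)-2-(7-methoxy-2-oxo-2H-chromen-6-yl)-1,4-dimethylcyclohex-3-ene-1-carbonyl chloride (not isolated) | COc1cc2oc(=O)ccc2cc1[C@H]1C=C(C)CC[C@@]1(C)C(=O)Cl | intermediate
19 | (1R,2R)-2-(7-methoxy-2-oxo-2H-chromen-6-yl)-1,4-dimethylcyclohex-3-ene-1-carbaldehyde | COc1cc2oc(=O)ccc2cc1[C@H]1C=C(C)CC[C@@]1(C)C=O | intermediate
20 | 6-[(1S,6S)-6-ethenyl-3,6-dimethylcyclohex-2-en-1-yl]-7-methoxy-2H-chromen-2-one | COc1cc2oc(=O)ccc2cc1[C@H]1C=C(C)CC[C@@]1(C)C=C | intermediate
21 | 7-hydroxy-2H-chromen-2-one | Oc1ccc2ccc(=O)oc2c1 | starting material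
22 | 7-hydroxy-8-iodo-2H-chromen-2-one | Oc1ccc2ccc(=O)oc2c1I | intermediate
23 | 8-iodo-7-methoxy-2H-chromen-2-one | COc1ccc2ccc(=O)oc2c1I | intermediate
24 | 7-methoxy-6-[(1S,6S)-6-[(E)-2-(7-methoxy-2-oxo-2H-chromen-8-yl)ethenyl]-3,6-dimethylcyclohex-2-en-1-yl]-2H-chromen-2-one | COc1cc2oc(=O)ccc2cc1[C@H]1C=C(C)CC[C@@]1(C)/C=C/c1c(OC)ccc2ccc(=O)oc12 | target

**Totals**
Total step count: 15.
Longest linear sequence: 12 steps (1, 2, 3, 5, 6, 7, 8, 9, 10, 11, 12, 15; from 1 to 24).

**Three steps most likely to fail**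

1. The enolate methylation in step 9. The amide base meets a coumarin, which is both a lactone and a Michael acceptor, and the anti-to-aryl facial selectivity is predicted by analogy, not measured. The fallback abandons enolate chemistry and builds both stereocentres in one catalytic asymmetric Diels–Alder reaction; it sets out from 3 and comes back to the route at 19.
   - Heck coupling of 3 with 2-methylbut-3-en-2-ol (Pd(OAc)2, P(o-tol)3, NaOAc, DMF, 110 °C) gives the tertiary allylic alcohol 6-[(1E)-3-hydroxy-3-methylbut-1-en-1-yl]-7-methoxy-2H-chromen-2-one F1.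
   - Dehydration with Burgess reagent in toluene at 80 °C gives the diene 7-methoxy-6-[(1E)-3-methylbuta-1,3-dien-1-yl]-2H-chromen-2-one F2.
   - F2 reacts with 2-methylprop-2-enal in CH2Cl2 at −78 → −20 °C under 20 mol% of an o-tolyl oxazaborolidinium bis(trifluoromethanesulfonyl)imide (from α,α-diphenylprolinol, o-tolylboroxine and HNTf2). The catalyst enantiomer is chosen by a test run for the (1R,2R) adduct.
   - The 1-aryl and 3-methyl groups of the diene both direct the quaternary carbon next to the aryl-bearing carbon, and the formyl-endo transition state puts aryl and CHO cis, which is aldehyde 19.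

2. The Ireland–Claisen rearrangement in step 6. LiN(SiMe3)2 again meets the coumarin, and any rearrangement through the axial-methyl chair erodes the ee. The fallback replaces the strong-base ester enolate by a decarboxylative malonate Claisen rearrangement that needs only a silylating agent; it sets out from 6 and comes back at 12.
   - Meldrum's acid is alkylated with 4-bromo-2-methylbut-1-ene (K2CO3, DMF) to 2,2-dimethyl-5-(3-methylbut-3-en-1-yl)-1,3-dioxane-4,6-dione F3.
   - Heating F3 with 6 in toluene at 90 °C opens the dioxanedione to the malonic half-ester 3-{[(2R,3E)-4-(7-methoxy-2-oxo-2H-chromen-6-yl)but-3-en-2-yl]oxy}-2-(3-methylbut-3-en-1-yl)-3-oxopropanoic acid F4.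
   - N,O-bis(trimethylsilyl)acetamide with 10 mol% KOAc in toluene at 110 °C turns F4 into its bis-silyl ketene acetal, which undergoes the same suprafacial [3,3] shift to 2-[(1R,2E)-1-(7-methoxy-2-oxo-2H-chromen-6-yl)but-2-en-1-yl]-2-(3-methylbut-3-en-1-yl)propanedioic acid F5 after aqueous work-up.
   - Thermal decarboxylation of F5 at 130 °C gives 12.

3. The final Heck coupling in step 15. A doubly ortho-substituted aryl iodide must insert a vinyl group that sits on a quaternary carbon, so slow insertion, hydrodeiodination or arylation of a coumarin C–H may compete. The fallback forms the same bond by Suzuki–Miyaura coupling with the alkene geometry fixed beforehand; it sets out from 19 (with 23 as partner) and comes back at 24.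
   - Takai olefination of 19 (CrCl2, CHI3, THF, 0 °C) gives 6-[(1S,6R)-6-[(E)-2-iodoethenyl]-3,6-dimethylcyclohex-2-en-1-yl]-7-methoxy-2H-chromen-2-one F6.
   - Miyaura borylation of 23 (B2pin2, Pd(dppf)Cl2, KOAc, dioxane, 90 °C) gives 7-methoxy-8-(4,4,5,5-tetramethyl-1,3,2-dioxaborolan-2-yl)-2H-chromen-2-one F7.
   - Coupling of F6 with F7 (Pd(PPh3)4, K3PO4, dioxane/H2O, 80 °C) gives 24 with retention of the E geometry.

**Further compounds**
F1 | step 9 | 6-[(1E)-3-hydroxy-3-methylbut-1-en-1-yl]-7-methoxy-2H-chromen-2-one | CC(C)(O)/C=C/c1cc2ccc(=O)oc2cc1OC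
F2 | step 9 | 7-methoxy-6-[(1E)-3-methylbuta-1,3-dien-1-yl]-2H-chromen-2-one | C=C(C)/C=C/c1cc2ccc(=O)oc2cc1OC
F3 | step 6 | 2,2-dimethyl-5-(3-methylbut-3-en-1-yl)-1,3-dioxane-4,6-dione | C=C(C)CCC1C(=O)OC(C)(C)OC1=O
F4 | step 6 | 3-{[(2R,3E)-4-(7-methoxy-2-oxo-2H-chromen-6-yl)but-3-en-2-yl]oxy}-2-(3-methylbut-3-en-1-yl)-3-oxopropanoic acid | C[C@@H](OC(=O)C(CCC(C)=C)C(=O)O)/C=C/c1cc2ccc(=O)oc2cc1OC
F5 | step 6 | 2-[(1R,2E)-1-(7-methoxy-2-oxo-2H-chromen-6-yl)but-2-en-1-yl]-2-(3-methylbut-3-en-1-yl)propanedioic acid | C/C=C/[C@H](c1cc2ccc(=O)oc2cc1OC)C(CCC(C)=C)(C(=O)O)C(=O)O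
F6 | step 15 | 6-[(1S,6R)-6-[(E)-2-iodoethenyl]-3,6-dimethylcyclohex-2-en-1-yl]-7-methoxy-2H-chromen-2-one | COc1cc2oc(=O)ccc2cc1[C@H]1C=C(C)CC[C@@]1(C)/C=C/I
F7 | step 15 | 7-methoxy-8-(4,4,5,5-tetramethyl-1,3,2-dioxaborolan-2-yl)-2H-chromen-2-one | COc1ccc2ccc(=O)oc2c1B1OC(C)(C)C(C)(C)O1
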